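**Retrosynthetic overview**

- Target ⇒ (O-demethylation) 1-(3,5-dimethoxyphenyl)tricosan-2-one ⇒ (alcohol oxidation) 1-(3,5-dimethoxyphenyl)tricosan-2-ol.
- Key disconnection: the ring C5–C1'H2 bond and the C2'–C3' bond are cut in one operation, giving three components: 3,5-dimethoxyphenyl triflate, vinylboronic acid pinacol ester (C1' and C2') and heneicosylmagnesium bromide (C3'–C23'). The C2'–B bond left by the coupling becomes the C2'–O bond.
- Enabling feature: the side chain's C1'H2–C2'(=O) unit is an oxygen-bearing carbon flanked by the benzylic CH2 on ring carbon C5 and by the unbranched C3'–C23' chain. It is a vinyl group in disguise (C1' = terminal carbon, C2' = boron-bearing carbon). Ring carbon C5, meta to the oxygens on C1 and C3 and out of reach of electrophilic substitution, is addressed as the C–O carbon of a 1,3,5-trioxygenated benzene.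
- Rings: the benzene ring, the only ring, is bought intact in 3,5-dimethoxyphenol; no ring is formed in the route.

Key step: step 2

Remark: 1-bromoheneicosane is taken as a catalogue compound, and the C2' stereocentre created in step 2 is transient (it becomes the carbonyl carbon), so compounds 7 and 8 are drawn without a defined configuration.

**Route**

Step 1
Reactants: 1 3,5-dimethoxyphenol
Product: 2 3,5-dimethoxyphenyl trifluoromethanesulfonate
Conditions: Tf2O, pyridine, CH2Cl2, 0 °C
Reagents that add atoms: trifluoromethanesulfonic anhydride, O=S(=O)(OS(=O)(=O)C(F)(F)F)C(F)(F)F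
Why: O-sulfonylation of a phenol with triflic anhydride and pyridine (aryl triflate formation) is fast at 0 °C, the methyl ethers are inert, and the non-acidic medium should leave the electron-rich ring untouched.

Step 2
Reactants: 2 3,5-dimethoxyphenyl trifluoromethanesulfonate; 3 1-bromoheneicosane; 4 vinylboronic acid pinacol ester (4,4,5,5-tetramethyl-2-vinyl-1,3,2-dioxaborolane)
Product: 8 1-(3,5-dimethoxyphenyl)tricosan-2-ol, via heneicosylmagnesium bromide 5 (not isolated), via vinylboron ate complex 6 (not isolated), via secondary pinacol boronate 7 (not isolated)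
Conditions: 3, Mg, THF, 45 °C; then 4, THF, 0 °C to rt; then NaOTf, 2, Pd(OAc)2 (cat.), MandyPhos ligand 2,2'-bis[(dimethylamino)(phenyl)methyl]-1,1'-bis(diphenylphosphino)ferrocene (cat., either enantiomer), THF/DMSO, 40–60 °C; then aq. NaOH, H2O2, 0 °C to rt
Reagents that add atoms: hydrogen peroxide, OO
Why: Conjunctive cross-coupling: Grignard reagent 5 adds to boron of 4 to give the four-coordinate ate complex 6, oxidative addition of triflate 2 to zerovalent palladium gives a cationic arylpalladium species that binds the vinyl group of 6 and induces a 1,2-metallate shift (heneicosyl moves from boron to the boron-bearing carbon while the terminal carbon bonds to palladium), and reductive elimination then forges the ring C5–C1'H2 bond to give boronate 7, which alkaline H2O2 oxidises with retention to alcohol 8. The closest known reaction type is the palladium/MandyPhos-catalysed conjunctive coupling of Grignard-derived vinylboron ate complexes with aryl triflates in the presence of NaOTf, which gives 1-aryl-2-alkanols of exactly this pattern after oxidation. No ring is closed. The single new stereocentre, C2', is set by the planar-chiral ligand, which decides the alkene face bound by palladium in the anti-periplanar migration, but its sense is immaterial because C2' becomes the carbonyl carbon in step 3. The step needs the metallate shift to outrun direct Suzuki–Miyaura transfer of vinyl or alkyl from boron and β-hydride elimination of the alkylpalladium intermediate; the triflate leaving group (cationic palladium, strong alkene binding), the non-migrating pinacolate oxygens, the chelating bisphosphine and NaOTf as scavenger of the bromide brought in by 5 secure this. Regiochemistry (aryl on the terminal CH2, alkyl and the future oxygen on the internal carbon) follows from the mechanism, since migration can only end at the carbon attached to boron.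

Step 3
Reactants: 8 1-(3,5-dimethoxyphenyl)tricosan-2-ol
Product: 9 1-(3,5-dimethoxyphenyl)tricosan-2-one
Conditions: Dess–Martin periodinane, CH2Cl2, 0 °C to rt
Reagents that add atoms: none
Why: Dess–Martin oxidation of a secondary alcohol to the ketone runs under mild conditions free of electrophilic halogen, so the electron-rich dimethoxyarene and the benzylic CH2 should be left alone while the transient C2' stereocentre disappears.

Step 4
Reactants: 9 1-(3,5-dimethoxyphenyl)tricosan-2-one
Product: 10 5-(2'-oxotricosyl)resorcinol
Conditions: BBr3 (excess), CH2Cl2, −78 °C to rt; then H2O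
Reagents that add atoms: none
Why: Lewis-acid cleavage of aryl methyl ethers with BBr3 (boron coordination to oxygen, bromide attack on methyl, hydrolysis of the aryl borates on work-up) should free both phenols, with excess reagent compensating for complexation by the ketone, which is released unchanged on aqueous quench.

**Compound list**

1 | 3,5-dimethoxyphenol | COc1cc(O)cc(OC)c1 | starting material
2 | 3,5-dimethoxyphenyl trifluoromethanesulfonate | COc1cc(OS(=O)(=O)C(F)(F)F)cc(OC)c1 | intermediate
3 | 1-bromoheneicosane | CCCCCCCCCCCCCCCCCCCCCBr | starting material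
4 | vinylboronic acid pinacol ester (4,4,5,5-tetramethyl-2-vinyl-1,3,2-dioxaborolane) | C=CB1OC(C)(C)C(C)(C)O1 | starting material
5 | heneicosylmagnesium bromide | CCCCCCCCCCCCCCCCCCCCC[Mg]Br | intermediate
6 | bromomagnesium heneicosyl(pinacolato)vinylborate (vinylboron ate complex) | CCCCCCCCCCCCCCCCCCCCC[B-]1(C=C)OC(C)(C)C(C)(C)O1.[Mg+]Br | intermediate
7 | 2-[1-(3,5-dimethoxyphenyl)tricosan-2-yl]-4,4,5,5-tetramethyl-1,3,2-dioxaborolane (either C2 configuration) | CCCCCCCCCCCCCCCCCCCCCC(Cc1cc(OC)cc(OC)c1)B1OC(C)(C)C(C)(C)O1 | intermediate
8 | 1-(3,5-dimethoxyphenyl)tricosan-2-ol (either C2 configuration) | CCCCCCCCCCCCCCCCCCCCCC(O)Cc1cc(OC)cc(OC)c1 | intermediate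
9 | 1-(3,5-dimethoxyphenyl)tricosan-2-one | CCCCCCCCCCCCCCCCCCCCCC(=O)Cc1cc(OC)cc(OC)c1 | intermediate
10 | 5-(2'-oxotricosyl)resorcinol, 1-(3,5-dihydroxyphenyl)tricosan-2-one (achiral) | CCCCCCCCCCCCCCCCCCCCCC(=O)Cc1cc(O)cc(O)c1 | target

**Step count**

Total step count: 4
Longest linear sequence: 4 steps (1 → 2 → 8 → 9 → 10)

**Steps most likely to fail**

Step 2 (key step). What may go wrong:
- direct Suzuki–Miyaura-type transfer of the vinyl or alkyl group from boron to palladium instead of the metallate shift;
- β-hydride elimination of the alkylpalladium intermediate;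
- incomplete ate-complex formation because the waxy C21 Grignard reagent forms sluggishly and homocouples.

Fallback: it sets out from triflate 2. Stille allylation with allyltributylstannane (Pd(PPh3)4, LiCl, DMF, 90 °C) should give 1-allyl-3,5-dimethoxybenzene F1, which forms the same ring C5–C1' bond by a classical coupling. Epoxidation (mCPBA, CH2Cl2, 0 °C) should give racemic 2-[(3,5-dimethoxyphenyl)methyl]oxirane F2. Copper-catalysed opening at the terminal epoxide carbon with eicosylmagnesium bromide F3 (from commercial 1-bromoeicosane and Mg; CuI cat., THF, −30 to 0 °C) should give alcohol 8, where the route is rejoined before step 3.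

Step 4. What may go wrong: cleavage stalling after the first methyl ether, or Lewis-acid-promoted enolisation and self-condensation of the benzyl ketone during prolonged exposure.

Fallback: the phenols are carried as benzyl ethers instead. It sets out from ate complex 6 (made as in step 2 from 3 and 4). Coupling under the step 2 conditions with 3,5-bis(benzyloxy)phenyl trifluoromethanesulfonate F4 (from commercial 3,5-bis(benzyloxy)phenol, Tf2O, pyridine) should give 2-{1-[3,5-bis(benzyloxy)phenyl]tricosan-2-yl}-4,4,5,5-tetramethyl-1,3,2-dioxaborolane F5 (not isolated). Oxidation with NaOH/H2O2 should then give 1-[3,5-bis(benzyloxy)phenyl]tricosan-2-ol F6. Dess–Martin oxidation should give 1-[3,5-bis(benzyloxy)phenyl]tricosan-2-one F7. Neutral hydrogenolysis (H2, Pd/C, EtOAc/EtOH, rt) should remove both benzyl groups without touching the ketone, returning to the route at target 10.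

Step 3. What may go wrong: over-oxidation at the doubly activated C1' methylene, or self-condensation of the enolisable benzyl ketone during work-up.

Fallback: the ketone oxidation level is reached by C–C bond formation instead of oxidation. It sets out from triflate 2. Tricosan-2-one F8 is made from commercial docosanoyl chloride and MeMgBr (Fe(acac)3 cat., THF, −78 °C). Palladium-catalysed ketone α-arylation of F8 with 2 (Pd(OAc)2, Xantphos, K3PO4, toluene, 80 °C, ketone in excess) is expected to arylate the less hindered methyl terminus and give ketone 9 directly. The route is rejoined at 9 before step 4.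

**Further compounds**

F1 | step 2 | 1-allyl-3,5-dimethoxybenzene | C=CCc1cc(OC)cc(OC)c1
F2 | step 2 | 2-[(3,5-dimethoxyphenyl)methyl]oxirane (racemic) | COc1cc(CC2CO2)cc(OC)c1
F3 | step 2 | eicosylmagnesium bromide | CCCCCCCCCCCCCCCCCCCC[Mg]Br
F4 | step 4 | 3,5-bis(benzyloxy)phenyl trifluoromethanesulfonate | O=S(=O)(Oc1cc(OCc2ccccc2)cc(OCc2ccccc2)c1)C(F)(F)F
F5 | step 4 | 2-{1-[3,5-bis(benzyloxy)phenyl]tricosan-2-yl}-4,4,5,5-tetramethyl-1,3,2-dioxaborolane (either C2 configuration) | CCCCCCCCCCCCCCCCCCCCCC(Cc1cc(OCc2ccccc2)cc(OCc2ccccc2)c1)B1OC(C)(C)C(C)(C)O1
F6 | step 4 | 1-[3,5-bis(benzyloxy)phenyl]tricosan-2-ol (either C2 configuration) | CCCCCCCCCCCCCCCCCCCCCC(O)Cc1cc(OCc2ccccc2)cc(OCc2ccccc2)c1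
F7 | step 4 | 1-[3,5-bis(benzyloxy)phenyl]tricosan-2-one | CCCCCCCCCCCCCCCCCCCCCC(=O)Cc1cc(OCc2ccccc2)cc(OCc2ccccc2)c1
F8 | step 3 | tricosan-2-one | CCCCCCCCCCCCCCCCCCCCCC(C)=O
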